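(Readings and results come from a simulation with constants of no real substance; the scatter is artificial.)

I started from the easy count: each G that turns takes one Q, as I assumed, so in the flask G is the limiting reagent, and turning all of it spends a share s = 0.400 of the Q.

| flask | G | Q | remark | time | volume of the second phase over the first |
|---|---|---|---|---|---|
| east | 0.44 M | 2.2 M | run made earlier |  |  |
| west | 0.66 M | 2.2 M | run made earlier |  |  |
| flask | 0.88 M | 2.20 M |  | 15 h | 1.0 |

- east (time / h: X / %, G / %): 1.00: 15, 87; 3.00: 47, 52; 5.00: 70, 29; 8.00: 84, 17; 12.0: 97, 7; 15.0: 97, 1
- west (time / h: X / %, G / %): 1.00: 15, 86; 3.00: 48, 50; 5.00: 69, 32; 8.00: 81, 16; 12.0: 96, 8; 15.0: 97, 6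

(scatter of a reading: 1.5 percentage points)

- in the second phase: Q; everything else is in the first
- charges count per volume of the first phase; a concentration in a rate is the amount of a species over the volume of its own phase; every rate counts per litre of the first phase
- the earlier runs hold the two phases in the same ratio of volumes as the flask asked about

* the X standing at 15 h, as a percentage of the G charged
* the change that raises the amount of X at 15 h, in percent of the G charged most ("none" if none brings more than 2 percentage points) (summer / noon / none)
* amount of X at 15 h, in percent of the G charged, after noon

How fast does it go? I took the rate as κ times G times the Q left. Integrated, the fraction of G left is (one − s)/(E − s), with E = exp(κ(Q − G)t), charges in the bracket. Solved on the G readings at 8.00 h, this gave 0.00188 L mol⁻¹ min⁻¹ in east and 0.00209 L mol⁻¹ min⁻¹ in west. I kept their mean, 0.00198 L mol⁻¹ min⁻¹, as κ, the second-order constant per G and per Q left.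

For the flask, E = 10.6, so my X at 15 h was 94.1%.

Which change pays? Noon, which doubles the amount of Q, gave 99.9% in my reckoning by the same formula, a gain of 5.8 percentage points. Summer doubles the transfer coefficient of Q. The east G reading at 1.00 h stood behind the rate κ gives by a delay of 0.468 h, as far as one scattered reading shows, and in my estimate giving the whole of that delay back to the flask gains 0.42 points, less than noon.

The forecast said 94.5% for the flask, and it named noon with 99.3%, in its words “Doubling Q roughly doubles the rate”; its 94.5% stood a little higher than my 94.1%.

The flask gave 95.5%, with noon gaining 4.5 points, summer 0.37 points, and 99.9% after noon.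

    L ⇌ Q, rate k1*([L] - [Q]/K1) per volume of the first phase (partition coefficient = 0.660, kL = 0.0101 min⁻¹)
    G + L → X (k = 0.00388 L mol⁻¹ min⁻¹)

The X of the flask has moved 5 points at a Q charge of 1.77 M with the time held, or at a time of 11.1 h with the amounts held. The neighbour with 2.2 M of G has equal charges, so s is one and the integral becomes one/(one + κGt). That gives X of 79.7%, and the neighbour gave 80.7%, with 19% of its G left, L, the reagent in the first phase, at 0.249 M and Q at 8.00% of its own charge.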